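**Retrosynthetic overview**
1. Target 17 comes from its benzyl ether 16 by hydrogenolysis (last step).
2. Benzofuran ring (formed last): disconnect C2–C3 and O–C2 into aryl bromide 9, the two-carbon alkyne 12 and iodophenol 11 (two Sonogashira couplings, then 5-endo-dig closure).
3. Dihydrobenzofuran ring (formed second, key step): disconnect C3–C3a of ester 8 back to (S)-flavanone 6. The ketone α-carbon is made electrophilic by trivalent iodine (an enolonium equivalent) and is captured by the migrating aryl carbon, which contracts the ring and sets C3 trans to C2.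
4. Pyranone ring (formed first): 6 comes from chromone 4 and arylboronic acid 5 by rhodium-catalysed asymmetric 1,4-addition (sets C2); 4 comes from acetophenone 1 by bromination and amide-acetal annulation.
5. Ring order: chromone, flavanone, ring-contracted dihydrobenzofuran, benzofuran.

Assumption: (S)-MeO-F12-BIPHEP is taken to give the 2S flavanone, as (S)-BINAP-type ligands do with cyclic enones; if the rotation of 6 shows the opposite sense, the mirror-image ligand is used.

**Route**

Step 1
Reactants: 1 1-(2-hydroxy-3-methoxyphenyl)ethan-1-one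
Product: 2 1-(5-bromo-2-hydroxy-3-methoxyphenyl)ethan-1-one
Conditions: NBS (1.05 equiv), MeCN, 0 °C to rt
Reagents that add atoms: N-bromosuccinimide O=C1CCC(=O)N1Br
Why: Electrophilic aromatic bromination goes to the only open position para to the free phenol, which is also meta to the acetyl group, so the 5-bromo ketone forms without touching the methyl ketone.

Step 2
Reactants: 2 1-(5-bromo-2-hydroxy-3-methoxyphenyl)ethan-1-one
Product: 4 6-bromo-8-methoxy-4H-chromen-4-one, via enaminone 3 (not isolated)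
Conditions: (i) Me2NCH(OMe)2 (1.5 equiv), toluene, 100 °C; (ii) AcOH, 90 °C
Reagents that add atoms: N,N-dimethylformamide dimethyl acetal COC(OC)N(C)C
Why: Condensation of the methyl ketone with the amide acetal gives the enaminone, and acid-promoted addition of the phenol to its β-carbon with loss of dimethylamine is the standard chromone annulation, with no stereocentre involved.

Step 3
Reactants: 4 6-bromo-8-methoxy-4H-chromen-4-one; 5 [4-(benzyloxy)-3-methoxyphenyl]boronic acid
Product: 6 (2S)-2-[4-(benzyloxy)-3-methoxyphenyl]-6-bromo-8-methoxy-2,3-dihydro-4H-chromen-4-one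
Conditions: [RhCl(C2H4)2]2 (2.5 mol%), (S)-MeO-F12-BIPHEP (5.5 mol%), KOH (10 mol%), 5 (2 equiv), toluene/H2O (10:1), 25 °C
Reagents that add atoms: none
Why: In this Hayashi–Miyaura asymmetric 1,4-addition the aryl-rhodium species adds to one face of the chromone enone under control of the electron-poor atropisomeric bisphosphine, which creates C2 as the S centre, and the mild room-temperature conditions avoid ring-opening of the flavanone to the chalcone and so avoid racemisation.

Step 4
Reactants: 6 (2S)-2-[4-(benzyloxy)-3-methoxyphenyl]-6-bromo-8-methoxy-2,3-dihydro-4H-chromen-4-one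
Product: 8 methyl (2S,3S)-2-[4-(benzyloxy)-3-methoxyphenyl]-5-bromo-7-methoxy-2,3-dihydro-1-benzofuran-3-carboxylate, via enol ether 7 (not isolated)
Conditions: PhI(OAc)2 (1.3 equiv), conc. H2SO4 (0.5 equiv), HC(OMe)3, 0 °C to rt; aq. NaHCO3 work-up
Reagents that add atoms: trimethyl orthoformate COC(OC)OC; water O
Why: This is the hypervalent-iodine oxidative ring contraction of a flavanone (an oxidative 1,2-aryl shift of the semipinacol type), in which electrophilic trivalent iodine bonds to the normally nucleophilic α-carbon C3 of enol ether 7 on the face anti to the C2 aryl group and turns it into an enolonium equivalent, the oxygen-activated aryl carbon C4a (also a nucleophile by nature) then migrates from C4 to C3 with inversion as iodobenzene leaves, so the new C3–C3a bond and the C3 stereocentre form trans to the untouched 2S centre while the dimethoxycarbenium ion left at C4 ends as the methyl ester.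

Step 5
Reactants: 8 methyl (2S,3S)-2-[4-(benzyloxy)-3-methoxyphenyl]-5-bromo-7-methoxy-2,3-dihydro-1-benzofuran-3-carboxylate
Product: 9 [(2S,3R)-2-[4-(benzyloxy)-3-methoxyphenyl]-5-bromo-7-methoxy-2,3-dihydro-1-benzofuran-3-yl]methanol
Conditions: LiBH4 (2 equiv), THF, 0 °C to rt; aq. NH4Cl
Reagents that add atoms: none
Why: Chemoselective hydride reduction of the methyl ester gives the primary alcohol without touching the aryl bromide or the benzyl ether and without epimerising C3, whose descriptor changes from S to R only because the substituent priorities change.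

Step 6
Reactants: 10 4-(3-hydroxypropyl)-2-methoxyphenol
Product: 11 4-(3-hydroxypropyl)-2-iodo-6-methoxyphenol
Conditions: I2 (1.05 equiv), NaHCO3 (1.5 equiv), THF/H2O (1:1), 0 °C to rt
Reagents that add atoms: iodine (I2), SMILES II
Why: Electrophilic iodination of the phenoxide goes to the only free position ortho to the phenol oxygen because the para position carries the side chain, as is usual for 4-alkylguaiacols.

Step 7
Reactants: 9 [(2S,3R)-2-[4-(benzyloxy)-3-methoxyphenyl]-5-bromo-7-methoxy-2,3-dihydro-1-benzofuran-3-yl]methanol; 12 ethynyl(trimethyl)silane; 11 4-(3-hydroxypropyl)-2-iodo-6-methoxyphenol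
Product: 16 3-{2-[(2S,3R)-2-[4-(benzyloxy)-3-methoxyphenyl]-3-(hydroxymethyl)-7-methoxy-2,3-dihydro-1-benzofuran-5-yl]-7-methoxy-1-benzofuran-5-yl}propan-1-ol, via silylalkyne 13 (not isolated), via terminal alkyne 14 (not isolated), via alkynylphenol 15 (not isolated)
Conditions: (i) 12 (1.05 equiv), Pd(PhCN)2Cl2 (3 mol%), P(t-Bu)3·HBF4 (6 mol%), CuI (3 mol%), i-Pr2NH, dioxane, 25–40 °C; (ii) 11 (1.1 equiv), K2CO3 (3 equiv), MeOH, 60 °C
Reagents that add atoms: none
Why: A one-pot sequence of Sonogashira coupling of the aryl bromide, methanolysis of the C–Si bond, a second Sonogashira coupling with the more reactive aryl iodide and base/copper-promoted 5-endo-dig cyclisation of the ortho-alkynylphenol is the classical domino route to 2-arylbenzofurans, and it tolerates the free hydroxyl groups and touches no stereocentre.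

Step 8
Reactants: 16 3-{2-[(2S,3R)-2-[4-(benzyloxy)-3-methoxyphenyl]-3-(hydroxymethyl)-7-methoxy-2,3-dihydro-1-benzofuran-5-yl]-7-methoxy-1-benzofuran-5-yl}propan-1-ol
Product: 17 4-[(2S,3R)-3-(hydroxymethyl)-5-[5-(3-hydroxypropyl)-7-methoxy-1-benzofuran-2-yl]-7-methoxy-2,3-dihydro-1-benzofuran-2-yl]-2-methoxyphenol
Conditions: H2 (1 atm), 10% Pd/C, EtOAc/MeOH (1:1), rt, 1–2 h, stopped at full conversion
Reagents that add atoms: none
Why: Catalytic hydrogenolysis of the benzyl aryl ether at 1 atm is much faster than reduction of the 2-arylbenzofuran or cleavage of the cyclic benzylic ether, so the phenol is released with both stereocentres intact.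

**Compound list**
1 | 1-(2-hydroxy-3-methoxyphenyl)ethan-1-one | CC(=O)c1cccc(OC)c1O | starting material
2 | 1-(5-bromo-2-hydroxy-3-methoxyphenyl)ethan-1-one | CC(=O)c1cc(Br)cc(OC)c1O | intermediate
3 | (E)-1-(5-bromo-2-hydroxy-3-methoxyphenyl)-3-(dimethylamino)prop-2-en-1-one (enaminone, not isolated) | CN(C)/C=C/C(=O)c1cc(Br)cc(OC)c1O | intermediate
4 | 6-bromo-8-methoxy-4H-chromen-4-one | O=c1ccoc2c(OC)cc(Br)cc12 | intermediate
5 | [4-(benzyloxy)-3-methoxyphenyl]boronic acid | COc1cc(B(O)O)ccc1OCc1ccccc1 | starting material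
6 | (2S)-2-[4-(benzyloxy)-3-methoxyphenyl]-6-bromo-8-methoxy-2,3-dihydro-4H-chromen-4-one | O=C1C[C@@H](c2ccc(OCc3ccccc3)c(OC)c2)Oc2c(OC)cc(Br)cc12 | intermediate
7 | (2S)-2-[4-(benzyloxy)-3-methoxyphenyl]-6-bromo-4,8-dimethoxy-2H-chromene (enol ether, not isolated) | COC1=C[C@@H](c2ccc(OCc3ccccc3)c(OC)c2)Oc2c(OC)cc(Br)cc12 | intermediate
8 | methyl (2S,3S)-2-[4-(benzyloxy)-3-methoxyphenyl]-5-bromo-7-methoxy-2,3-dihydro-1-benzofuran-3-carboxylate (trans) | COc1cc([C@H]2Oc3c(OC)cc(Br)cc3[C@@H]2C(=O)OC)ccc1OCc1ccccc1 | intermediate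
9 | [(2S,3R)-2-[4-(benzyloxy)-3-methoxyphenyl]-5-bromo-7-methoxy-2,3-dihydro-1-benzofuran-3-yl]methanol (trans) | COc1cc([C@H]2Oc3c(OC)cc(Br)cc3[C@@H]2CO)ccc1OCc1ccccc1 | intermediate
10 | 4-(3-hydroxypropyl)-2-methoxyphenol (dihydroconiferyl alcohol) | COc1cc(CCCO)ccc1O | starting material
11 | 4-(3-hydroxypropyl)-2-iodo-6-methoxyphenol | COc1cc(CCCO)cc(I)c1O | intermediate
12 | ethynyl(trimethyl)silane | C#C[Si](C)(C)C | starting material
13 | [(2S,3R)-2-[4-(benzyloxy)-3-methoxyphenyl]-7-methoxy-5-[(trimethylsilyl)ethynyl]-2,3-dihydro-1-benzofuran-3-yl]methanol (not isolated) | COc1cc([C@H]2Oc3c(OC)cc(C#C[Si](C)(C)C)cc3[C@@H]2CO)ccc1OCc1ccccc1 | intermediate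
14 | [(2S,3R)-2-[4-(benzyloxy)-3-methoxyphenyl]-5-ethynyl-7-methoxy-2,3-dihydro-1-benzofuran-3-yl]methanol (not isolated) | COc1cc([C@H]2Oc3c(OC)cc(C#C)cc3[C@@H]2CO)ccc1OCc1ccccc1 | intermediate
15 | 2-{[(2S,3R)-2-[4-(benzyloxy)-3-methoxyphenyl]-3-(hydroxymethyl)-7-methoxy-2,3-dihydro-1-benzofuran-5-yl]ethynyl}-4-(3-hydroxypropyl)-6-methoxyphenol (not isolated) | COc1cc([C@H]2Oc3c(OC)cc(C#Cc4cc(CCCO)cc(OC)c4O)cc3[C@@H]2CO)ccc1OCc1ccccc1 | intermediate
16 | 3-{2-[(2S,3R)-2-[4-(benzyloxy)-3-methoxyphenyl]-3-(hydroxymethyl)-7-methoxy-2,3-dihydro-1-benzofuran-5-yl]-7-methoxy-1-benzofuran-5-yl}propan-1-ol | COc1cc([C@H]2Oc3c(OC)cc(-c4cc5cc(CCCO)cc(OC)c5o4)cc3[C@@H]2CO)ccc1OCc1ccccc1 | intermediate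
17 | 4-[(2S,3R)-3-(hydroxymethyl)-5-[5-(3-hydroxypropyl)-7-methoxy-1-benzofuran-2-yl]-7-methoxy-2,3-dihydro-1-benzofuran-2-yl]-2-methoxyphenol | COc1cc([C@H]2Oc3c(OC)cc(-c4cc5cc(CCCO)cc(OC)c5o4)cc3[C@@H]2CO)ccc1O | target

**Step count**
Total: 8 steps. Longest linear sequence: 7 steps (1, 2, 3, 4, 5, 7, 8); step 6 is a one-step side branch.

**Steps most likely to fail, with fallbacks**

Step 4 (ring contraction). The electron-rich C2 aryl group may migrate instead (giving an isoflavone), the flavanone may be dehydrogenated to the flavone, or the strong acid may erode the C2 configuration. The fallback sets out from 6 and comes back at 8, and replaces the one-pot oxidation by a stepwise halide route. Bromination of 6 with PhNMe3Br3 in THF at 0 °C gives the trans bromoketone (2R,3R)-2-[4-(benzyloxy)-3-methoxyphenyl]-3,6-dibromo-8-methoxy-2,3-dihydro-4H-chromen-4-one F5. Ketalisation with HC(OMe)3/MeOH and catalytic TsOH gives (2R,3R)-2-[4-(benzyloxy)-3-methoxyphenyl]-3,6-dibromo-4,4,8-trimethoxy-3,4-dihydro-2H-chromene F6. AgBF4 in MeOH/HC(OMe)3 at rt (or ZnBr2 in toluene at 90 °C) then pulls off the bromide while the aryl carbon shifts from C4 to C3 with inversion, the α-haloketal rearrangement known from 2-arylpropionic acid manufacture, and gives 8 with the same trans outcome.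

Step 3 (asymmetric 1,4-addition). Chromones are sluggish acceptors, the electron-rich boronic acid can protodeboronate, and the sense or level of induction may fall short. The fallback sets out from 2 and comes back at 6. Claisen–Schmidt condensation of 2 with 4-(benzyloxy)-3-methoxybenzaldehyde F1 (KOH, EtOH, 25 °C) gives (E)-3-[4-(benzyloxy)-3-methoxyphenyl]-1-(5-bromo-2-hydroxy-3-methoxyphenyl)prop-2-en-1-one F2. NaOAc in refluxing EtOH closes it by oxa-Michael addition to racemic 2-[4-(benzyloxy)-3-methoxyphenyl]-6-bromo-8-methoxy-2,3-dihydro-4H-chromen-4-one F3. Kinetic resolution by asymmetric transfer hydrogenation with RuCl(p-cymene)[(R,R)-TsDPEN] and HCO2H/Et3N in EtOAc at 25 °C, stopped near half conversion, reduces the 2R enantiomer to the cis alcohol (2R,4R)-2-[4-(benzyloxy)-3-methoxyphenyl]-6-bromo-8-methoxy-3,4-dihydro-2H-chromen-4-ol F4, which is removed by chromatography, and leaves 6.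

Step 7 (one-pot double Sonogashira and annulation). The electron-rich bromide may couple slowly, and premature desilylation can give the symmetrical diarylalkyne or Glaser products. The fallback sets out from 11 and comes back at 16, and makes the aryl–benzofuran bond by Suzuki coupling instead. Sonogashira coupling of 11 with 2-ethynyl-6-methyl-1,3,6,2-dioxazaborocane-4,8-dione F7 (PdCl2(PPh3)2, CuI, Et3N, DMF, 60 °C), with ring closure in the same flask, gives the boronate 2-[5-(3-hydroxypropyl)-7-methoxy-1-benzofuran-2-yl]-6-methyl-1,3,6,2-dioxazaborocane-4,8-dione F8. Slow-release Suzuki–Miyaura coupling of F8 with 9 (Pd(OAc)2, SPhos, K3PO4, dioxane/H2O, 60 °C) gives 16.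

**Further compounds**
F1 | step 3 | 4-(benzyloxy)-3-methoxybenzaldehyde | COc1cc(C=O)ccc1OCc1ccccc1
F2 | step 3 | (E)-3-[4-(benzyloxy)-3-methoxyphenyl]-1-(5-bromo-2-hydroxy-3-methoxyphenyl)prop-2-en-1-one | COc1cc(/C=C/C(=O)c2cc(Br)cc(OC)c2O)ccc1OCc1ccccc1
F3 | step 3 | racemic 2-[4-(benzyloxy)-3-methoxyphenyl]-6-bromo-8-methoxy-2,3-dihydro-4H-chromen-4-one | O=C1CC(c2ccc(OCc3ccccc3)c(OC)c2)Oc2c(OC)cc(Br)cc12
F4 | step 3 | (2R,4R)-2-[4-(benzyloxy)-3-methoxyphenyl]-6-bromo-8-methoxy-3,4-dihydro-2H-chromen-4-ol | O[C@@H]1C[C@H](c2ccc(OCc3ccccc3)c(OC)c2)Oc2c(OC)cc(Br)cc12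
F5 | step 4 | (2R,3R)-2-[4-(benzyloxy)-3-methoxyphenyl]-3,6-dibromo-8-methoxy-2,3-dihydro-4H-chromen-4-one | O=C1[C@H](Br)[C@@H](c2ccc(OCc3ccccc3)c(OC)c2)Oc2c(OC)cc(Br)cc12
F6 | step 4 | (2R,3R)-2-[4-(benzyloxy)-3-methoxyphenyl]-3,6-dibromo-4,4,8-trimethoxy-3,4-dihydro-2H-chromene | COC1(OC)[C@H](Br)[C@@H](c2ccc(OCc3ccccc3)c(OC)c2)Oc2c(OC)cc(Br)cc12
F7 | step 7 | 2-ethynyl-6-methyl-1,3,6,2-dioxazaborocane-4,8-dione | C#CB1OC(=O)CN(C)CC(=O)O1
F8 | step 7 | 2-[5-(3-hydroxypropyl)-7-methoxy-1-benzofuran-2-yl]-6-methyl-1,3,6,2-dioxazaborocane-4,8-dione | CN1CC(=O)OB(c2cc3cc(CCCO)cc(OC)c3o2)OC(=O)C1
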